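## The problem

The target 18 is a flavonol, a 2-aryl-4H-chromen-4-one with a free hydroxyl at C3 and a ring A that is oxygenated at every position except C6 (5-OH, 7-OMe, 8-OMe, O1 on C8a). It has no stereocentre, so the difficulty is regiochemical. The 5,7,8 pattern must be built without ambiguity against the isomeric 5,6,7 pattern, and the one free phenol at C5 must be told apart from five methyl ethers. The rings are joined through ring C (O1–C8a, C4a–C4, C4–C3, C3–C2, C2–O1), with ring B on C2. The 3-hydroxy-4-pyranone unit is oxidised by air in base, so the C3 oxygen should stay masked until a last, neutral step. Strong protic or Lewis acids endanger the methyl ethers, above all the crowded ones at C8 and C4'. The feature that opens a short route is that C8a and C4a are neighbouring ring A carbons carrying an oxygen (O1) and an acyl carbon (C4). That is the pair of groups a carboxylic acid hands to the two carbons of an aryne. The two substituents flanking this aryne, the C5 oxygen and the C8 methoxy group, can be made electronically unequal so that the oxygen goes to C8a.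

## Retrosynthesis

**End game.** Target 18 is taken back to its 3-O-benzyl ether 17 (O3–CH2Ph bond) and 17 to the 5-O-tosylate 16 (O5–S bond). The benzyl group keeps the 3-hydroxy-4-pyranone masked until a final hydrogenolysis. The sulfonate at C5 is the element that steers the key step, and its later cleavage by hydroxide is eased by the ortho carbonyl. Neither operation touches a methyl ether, so no selective demethylation is needed to single out the C5 oxygen.

**Key disconnection.** Flavone 16 is cut at three bonds of ring C: O1–C8a, C4a–C4 and O1–C2. This gives acrylic acid 5, which holds C2, C3, C4, O1 and all of ring B, and aryne 14, which holds ring A. Other cuts through ring C need a ring A that already carries four differentiated oxygens and a carbon substituent; here ring A needs only a strained triple bond between C8a and C4a. In the forward direction three things are asked: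
- the carboxylate oxygen adds to C8a;
- the acyl group migrates to C4a, giving the ortho-acyl phenoxide 15;
- the phenoxide displaces the methoxy group at C2 of the beta-methoxy enone.

The beta-methoxy group makes the closure an addition–elimination that arrives directly at the flavone oxidation level, with the C3 oxygen in place as its benzyl ether.

**The group on the C5 oxygen.** Aryne 14 is released by fluoride from silyl triflate 13. The C5 substituent must be a stronger sigma-acceptor than methoxy, so that the carbanion formed on addition prefers C4a and the nucleophile enters at C8a. It must also not leave from that carbanion. A second triflate would direct most strongly, but an aryl anion beside a triflate is the arrangement from which arynes are made, and it should expel triflate before the four-centre acyl transfer can occur. A tosylate keeps most of the inductive pull and the bulk, is a much poorer nucleofuge, and comes off under mild alkaline conditions. Precursor 13 is therefore traced to monotosylate 12 (O–S bond of the triflate) and 12 to silylcatechol 11 (O–S bond of the tosylate). The order matters: the open hydroxyl of 11 is tosylated first, and the hydroxyl beside silicon is left for the triflate, the only position from which elimination can start.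

**Silicon.** The C–Si bond of 11 is traced to the C–Br bond of bromocatechol 8. Both hydroxyls are silylated (9), bromine–lithium exchange and a retro-Brook shift move one silyl group from oxygen to the neighbouring carbon (10), and work-up frees the second hydroxyl. Silicon is thus delivered by the adjacent oxygen without a directed metalation. The forward step only requires that the exchange outrun attack of the alkyllithium on the silyl ethers, which is the normal course at low temperature.

**Ring A oxygens.** A free, electron-rich catechol is a poor substrate for clean monobromination, so the second oxygen is kept latent as a formyl group. Compound 8 comes from salicylaldehyde 7 by Dakin oxidation (the C–CHO bond becomes C–O), and 7 from commercial 2-hydroxy-4,5-dimethoxybenzaldehyde 6 by bromination. In 6 the aldehyde tempers the ring, and the only position activated by the free phenol is C3, between the hydroxyl and the C4 methoxy group. This carbon becomes C8a.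

**The acid.** Acid 5 is traced to its methyl ester 4 (ester C–O bond), 4 to beta-keto ester 3 (enol O–CH3 bond), and 3 to methyl 2-(benzyloxy)acetate 1 and 3,4,5-trimethoxybenzoyl chloride 2 (C3–C4 bond, crossed Claisen). This arm brings in ring B, the C3 oxygen and the carbon that becomes C4 in three steps from two commercial compounds. The forward steps need O- over C-methylation of the enolate of 3, and an ester hydrolysis that spares the enol ether.

## Roads not taken

**Alternative 1:** carbonylative ketone arylation.
- Cut: C4a–C4 and C4–C3, with carbon monoxide A4 as C4.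
- Forward key step: Pd(dba)2 (zerovalent palladium) and a bisphosphine join ring A iodide A2, A4 and the enolate of ketone A3 to give 1,3-diketone A1. Acid would then remove the methoxymethyl group and cyclodehydrate to flavone A5, and a boron trihalide would have to cleave both the benzyl ether and the methyl ether peri to the carbonyl.
- Merits: the reaction class is established, O1 is already on the ring so there is no regiochemical gamble, and the unmasking could be one operation.
- Weak points: A2 has oxygen substituents on both sides of the iodine, which slows oxidative addition and the capture of a crowded acylpalladium. A3 is an alpha-alkoxy ketone and gives a 2-substituted diketone, a less favourable case than a methyl ketone. No ring closes in the step. A2 needs four oxygens on ring A with one set apart, several steps from simple phenols. The C5 oxygen ends as one methyl ether among six and must be freed selectively.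
- Comparison: this road is the safer one in precedent and in orientation. The chosen plan sets against it a ring closure in the same operation, a C5 oxygen that is differentiated from the outset, a ring A precursor reached in five steps from a commercial aldehyde, and no pressurised toxic gas.

**Alternative 2:** umpolung closure at C3–C4.
- Cut: the C3–C4 bond.
- Forward key step: a triazolium-derived carbene with DBU turns the aryl aldehyde of dialdehyde A7 into an acyl anion equivalent that adds to the aliphatic aldehyde, closing ring C as the trans 3-hydroxychroman-4-one A6.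
- Merits: mild and metal-free; the C3 hydroxyl is created in place without a protecting group; O1 is attached beforehand by ordinary ether formation, so ring A orientation is not in question.
- Weak points: A7 contains an alpha-aryloxy-alpha-aryl acetaldehyde, which enolises, self-condenses and oxidises readily. The aryl aldehyde, crowded and electron-rich, is the reluctant partner for carbene addition; if the aliphatic aldehyde becomes the donor, the isomeric 4-hydroxy-3-ketone results. Two stereocentres are set and then erased, because A6 must still be dehydrogenated across C2–C3 and debenzylated. The salicylaldehyde behind A7 again needs four differentiated ring A oxygens.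
- Comparison: this road is better in mildness and in certainty of orientation. The chosen plan offers the flavone oxidation level directly, stable and crystalline-type precursors, and a convergent union of two fragments.

**Alternative 3:** ring A built last on a pyranone.
- Cut: the C4a–C5 bond.
- Forward key step: base cyclises the 3-oxobutanoate chain of pyranone A9 (made from kojic acid A10). C4a attacks the ester carbon C5 in a Claisen condensation, and enolisation gives the aromatic 5,7-dihydroxy-8-methoxy ring of A8. Selective 7-O-methylation (the 5-hydroxyl is held by the carbonyl) and debenzylation would follow.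
- Merits: the ring A oxygen pattern is fixed by construction and cannot come out as the 5,6,7 isomer; the chemistry is classical; A10 is cheap and supplies ring C with its C3 oxygen.
- Weak points: A9 needs a long linear build (arylation at the carbon that becomes C2, oxidation and methoxylation at C8, chain extension). In the cyclisation the most acidic site is the methylene between ketone and ester, whose enolate deactivates the ester that C4a must attack. Closure needs a second deprotonation at the vinylogous C8 position, and O-cyclisation can compete.
- Comparison: in regiochemical security this road is superior to the chosen one. The chosen plan answers with a much shorter, convergent sequence and a key step whose ring closure is simple once the acyl group is on C4a.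

Key step: step 9

Assumption: enol ethers 4, 5 and 15 are drawn as E isomers, but either isomer or a mixture serves, because C2 becomes tetrahedral before methoxide leaves; 6 is taken as a purchasable compound.

## Route

Step 1
Reactants: 1 methyl 2-(benzyloxy)acetate; 2 3,4,5-trimethoxybenzoyl chloride
Product: 3 methyl 2-(benzyloxy)-3-oxo-3-(3,4,5-trimethoxyphenyl)propanoate (racemic)
Conditions: LiN(i-Pr)2 (2.1 equiv), 1 (2.1 equiv), THF, −78 °C; then 2 (1.0 equiv), −78 → −40 °C; aq. NH4Cl
Reagents that add atoms: none
Why: Crossed Claisen acylation of the lithium enolate of 1 with an aroyl chloride; the second equivalent of enolate deprotonates the more acidic product and so prevents a second acylation. The new stereocentre at C2 is enolisable, forms racemic and disappears in step 2.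

Step 2
Reactants: 3 methyl 2-(benzyloxy)-3-oxo-3-(3,4,5-trimethoxyphenyl)propanoate
Product: 4 methyl (2E)-2-(benzyloxy)-3-methoxy-3-(3,4,5-trimethoxyphenyl)prop-2-enoate
Conditions: Cs2CO3, Me2SO4, DMF, 0 °C → rt
Reagents that add atoms: dimethyl sulfate, COS(=O)(=O)OC
Why: O-Alkylation of a beta-keto ester enolate: a hard electrophile and a weakly coordinated caesium enolate in DMF favour attack through the ketone oxygen, and C-methylation would have to build a fully substituted carbon bearing benzyloxy, aroyl and ester groups. The alkene geometry is of no consequence for step 9.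

Step 3
Reactants: 4 methyl (2E)-2-(benzyloxy)-3-methoxy-3-(3,4,5-trimethoxyphenyl)prop-2-enoate
Product: 5 (2E)-2-(benzyloxy)-3-methoxy-3-(3,4,5-trimethoxyphenyl)prop-2-enoic acid
Conditions: LiOH·H2O, THF/MeOH/H2O, 40 °C; then 1 M HCl to pH 3, 0 °C
Reagents that add atoms: lithium hydroxide, [Li+].[OH-]
Why: Saponification of a methyl ester by acyl–oxygen cleavage; once the carboxylate has formed, the beta-carbon is deactivated towards conjugate attack, and cold, brief acidification spares the enol ether.

Step 4
Reactants: 6 2-hydroxy-4,5-dimethoxybenzaldehyde
Product: 7 3-bromo-2-hydroxy-4,5-dimethoxybenzaldehyde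
Conditions: NBS (1.05 equiv), MeCN, 0 °C → rt
Reagents that add atoms: N-bromosuccinimide, O=C1CCC(=O)N1Br
Why: Electrophilic aromatic bromination: C3 is ortho to the free phenol and to the C4 methoxy group, the para position of the phenol is occupied, and C6 lies ortho to the deactivating formyl group, so substitution should occur at C3 only.

Step 5
Reactants: 7 3-bromo-2-hydroxy-4,5-dimethoxybenzaldehyde
Product: 8 3-bromo-4,5-dimethoxybenzene-1,2-diol
Conditions: 30 % H2O2, aq. NaOH, THF/H2O, 0 °C → rt, under N2; then dil. HCl
Reagents that add atoms: hydrogen peroxide, OO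
Why: Dakin oxidation of an ortho-hydroxybenzaldehyde: hydroperoxide adds to the aldehyde, the electron-rich aryl group migrates to oxygen and the formate is hydrolysed. Inert gas and an acidic work-up protect the catechol from autoxidation.

Step 6
Reactants: 8 3-bromo-4,5-dimethoxybenzene-1,2-diol
Product: 11 4,5-dimethoxy-3-(trimethylsilyl)benzene-1,2-diol, via bis-silyl ether 9 (not isolated), via lithium phenoxide 10 (not isolated)
Conditions: HMDS, THF, 70 °C, then evaporate; n-BuLi (1.1 equiv), THF, −78 → 0 °C; aq. NH4Cl/MeOH
Reagents that add atoms: hexamethyldisilazane, C[Si](C)(C)N[Si](C)(C)C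
Why: O-Silylation, bromine–lithium exchange and retro-Brook (1,3 O to C) silyl shift, the standard entry to ortho-silylphenols for aryne precursors. Only the silyl group on the oxygen next to the lithiated carbon can migrate, and the remaining aryl silyl ether is cleaved on mild aqueous work-up.

Step 7
Reactants: 11 4,5-dimethoxy-3-(trimethylsilyl)benzene-1,2-diol
Product: 12 2-hydroxy-4,5-dimethoxy-3-(trimethylsilyl)phenyl 4-methylbenzenesulfonate
Conditions: TsCl (1.0 equiv), Et3N (1.1 equiv), CH2Cl2, −20 → 0 °C
Reagents that add atoms: 4-methylbenzenesulfonyl chloride, Cc1ccc(S(Cl)(=O)=O)cc1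
Why: Selective sulfonylation of a 3-substituted catechol: the hydroxyl at C1 is open, while the one at C2 is shielded by the trimethylsilyl group, so one equivalent of sulfonyl chloride at low temperature should take the remote oxygen.

Step 8
Reactants: 12 2-hydroxy-4,5-dimethoxy-3-(trimethylsilyl)phenyl 4-methylbenzenesulfonate
Product: 13 4,5-dimethoxy-2-[(trifluoromethanesulfonyl)oxy]-3-(trimethylsilyl)phenyl 4-methylbenzenesulfonate
Conditions: Tf2O (1.2 equiv), pyridine, CH2Cl2, 0 °C
Reagents that add atoms: trifluoromethanesulfonic anhydride, O=S(=O)(OS(=O)(=O)C(F)(F)F)C(F)(F)F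
Why: Triflation of a hindered phenol with Tf2O and pyridine, as in the usual preparation of ortho-silylaryl triflates; the triflate ends on the oxygen ortho to silicon, the only position from which fluoride can trigger elimination.

Step 9
Reactants: 5 (2E)-2-(benzyloxy)-3-methoxy-3-(3,4,5-trimethoxyphenyl)prop-2-enoic acid; 13 4,5-dimethoxy-2-[(trifluoromethanesulfonyl)oxy]-3-(trimethylsilyl)phenyl 4-methylbenzenesulfonate
Product: 16 3-(benzyloxy)-7,8-dimethoxy-4-oxo-2-(3,4,5-trimethoxyphenyl)-4H-chromen-5-yl 4-methylbenzenesulfonate, via aryne 14 (not isolated), via ortho-acyl phenoxide 15 (not isolated)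
Conditions: 13 (1.0 equiv), 5 (1.3 equiv), CsF (4 equiv), THF, 100 °C (sealed tube)
Reagents that add atoms: none
Why: Proposed new method: fluoride removes silicon from 13, the C8a carbanion expels the C4a triflate and aryne 14 forms; the caesium carboxylate of 5 adds through oxygen to C8a, the resulting C4a carbanion attacks the aryl ester carbonyl (4-exo-trig) and the four-membered alkoxide opens to the ortho-acyl phenoxide 15, a net insertion into the acid C–O bond. The closest known reaction type is the fluoride-induced insertion of arynes into the C–O bond of carboxylic acids, which gives ortho-hydroxyaryl ketones and, from unsaturated acids, chromanones and flavones; new here are an aryne flanked by two different oxygens and a closure by addition–elimination. Ring C closes by 6-endo-trig conjugate addition of the C8a phenoxide to C2 of the beta-methoxy enone followed by loss of methoxide, for which either alkene isomer serves. No stereocentre is formed. The selectivity needed is regiochemical: oxygen must go to C8a and the acyl group to C4a, which should follow because the C5 sulfonate is a stronger sigma-acceptor and bulkier than the C8 methoxy group, so the carbanion develops at C4a and the nucleophile enters at the distal carbon. The tosylate is a poor enough nucleofuge that the C4a carbanion should transfer the acyl group before it can expel the sulfonate, which a triflate in this position would not allow. THF is used instead of acetonitrile so that the solvent does not protonate the carbanion before acyl transfer.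

Step 10
Reactants: 16 3-(benzyloxy)-7,8-dimethoxy-4-oxo-2-(3,4,5-trimethoxyphenyl)-4H-chromen-5-yl 4-methylbenzenesulfonate
Product: 17 3-(benzyloxy)-5-hydroxy-7,8-dimethoxy-2-(3,4,5-trimethoxyphenyl)-4H-chromen-4-one
Conditions: KOH (aq., 3 equiv), THF/MeOH, 50 °C; then AcOH
Reagents that add atoms: none
Why: Alkaline cleavage of an aryl tosylate by attack at sulfur; the sulfonate is activated because the departing phenoxide is ortho to the C4 carbonyl, and the benzyl ether keeps the C3 oxygen masked while base is present.

Step 11
Reactants: 17 3-(benzyloxy)-5-hydroxy-7,8-dimethoxy-2-(3,4,5-trimethoxyphenyl)-4H-chromen-4-one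
Product: 18 3,5-dihydroxy-7,8-dimethoxy-2-(3,4,5-trimethoxyphenyl)-4H-chromen-4-one
Conditions: H2 (1 atm), 10 % Pd/C, EtOAc/MeOH, rt
Reagents that add atoms: none
Why: Hydrogenolysis of a benzyl ether over Pd/C; the tetrasubstituted C2–C3 double bond of the chromenone is not reduced at balloon pressure, and no base is present to promote oxidation of the freed flavonol.

## Compound list

1 | methyl 2-(benzyloxy)acetate | COC(=O)COCc1ccccc1 | starting material
2 | 3,4,5-trimethoxybenzoyl chloride | COc1cc(C(=O)Cl)cc(OC)c1OC | starting material
3 | methyl 2-(benzyloxy)-3-oxo-3-(3,4,5-trimethoxyphenyl)propanoate (racemic; one enantiomer drawn) | COC(=O)[C@@H](OCc1ccccc1)C(=O)c1cc(OC)c(OC)c(OC)c1 | intermediate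
4 | methyl (2E)-2-(benzyloxy)-3-methoxy-3-(3,4,5-trimethoxyphenyl)prop-2-enoate | COC(=O)/C(OCc1ccccc1)=C(\OC)c1cc(OC)c(OC)c(OC)c1 | intermediate
5 | (2E)-2-(benzyloxy)-3-methoxy-3-(3,4,5-trimethoxyphenyl)prop-2-enoic acid | OC(=O)/C(OCc1ccccc1)=C(\OC)c1cc(OC)c(OC)c(OC)c1 | intermediate
6 | 2-hydroxy-4,5-dimethoxybenzaldehyde | COc1cc(O)c(C=O)cc1OC | starting material
7 | 3-bromo-2-hydroxy-4,5-dimethoxybenzaldehyde | COc1cc(C=O)c(O)c(Br)c1OC | intermediate
8 | 3-bromo-4,5-dimethoxybenzene-1,2-diol | COc1cc(O)c(O)c(Br)c1OC | intermediate
9 | 3-bromo-4,5-dimethoxy-1,2-bis[(trimethylsilyl)oxy]benzene | COc1cc(O[Si](C)(C)C)c(O[Si](C)(C)C)c(Br)c1OC | intermediate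
10 | lithium 3,4-dimethoxy-2-(trimethylsilyl)-6-[(trimethylsilyl)oxy]phenolate | [Li+].[O-]c1c(O[Si](C)(C)C)cc(OC)c(OC)c1[Si](C)(C)C | intermediate
11 | 4,5-dimethoxy-3-(trimethylsilyl)benzene-1,2-diol | COc1cc(O)c(O)c([Si](C)(C)C)c1OC | intermediate
12 | 2-hydroxy-4,5-dimethoxy-3-(trimethylsilyl)phenyl 4-methylbenzenesulfonate | COc1cc(OS(=O)(=O)c2ccc(C)cc2)c(O)c([Si](C)(C)C)c1OC | intermediate
13 | 4,5-dimethoxy-2-[(trifluoromethanesulfonyl)oxy]-3-(trimethylsilyl)phenyl 4-methylbenzenesulfonate | COc1cc(OS(=O)(=O)c2ccc(C)cc2)c(OS(=O)(=O)C(F)(F)F)c([Si](C)(C)C)c1OC | intermediate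
14 | 3,4-dimethoxy-6-(tosyloxy)benzyne (4,5-dimethoxy-2,3-didehydrophenyl 4-methylbenzenesulfonate) | COC1=C(OC)C#CC(OS(=O)(=O)c2ccc(C)cc2)=C1 | intermediate
15 | 2-[(2E)-2-(benzyloxy)-3-methoxy-3-(3,4,5-trimethoxyphenyl)prop-2-enoyl]-3-hydroxy-4,5-dimethoxyphenyl 4-methylbenzenesulfonate (present as its caesium phenoxide) | COc1cc(OS(=O)(=O)c2ccc(C)cc2)c(C(=O)/C(OCc2ccccc2)=C(\OC)c2cc(OC)c(OC)c(OC)c2)c(O)c1OC | intermediate
16 | 3-(benzyloxy)-7,8-dimethoxy-4-oxo-2-(3,4,5-trimethoxyphenyl)-4H-chromen-5-yl 4-methylbenzenesulfonate | COc1cc(-c2oc3c(OC)c(OC)cc(OS(=O)(=O)c4ccc(C)cc4)c3c(=O)c2OCc2ccccc2)cc(OC)c1OC | intermediate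
17 | 3-(benzyloxy)-5-hydroxy-7,8-dimethoxy-2-(3,4,5-trimethoxyphenyl)-4H-chromen-4-one | COc1cc(-c2oc3c(OC)c(OC)cc(O)c3c(=O)c2OCc2ccccc2)cc(OC)c1OC | intermediate
18 | 3,5-dihydroxy-7,8-dimethoxy-2-(3,4,5-trimethoxyphenyl)-4H-chromen-4-one (3,5-dihydroxy-7,8,3',4',5'-pentamethoxyflavone) | COc1cc(-c2oc3c(OC)c(OC)cc(O)c3c(=O)c2O)cc(OC)c1OC | target

## Step count and least certain steps

Total: 11 steps. Longest linear sequence: 8 steps (steps 4 to 11, from 6); the acid arm (steps 1 to 3) joins at step 9.

**Step 9 (key step).** Three things may go wrong.
- The carboxylate may add at C4a instead of C8a: the inductive margin of a tosylate over a methoxy group is smaller than that of a triflate, and the C7 methoxy group pulls weakly in the wrong direction.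
- The C4a carbanion may be protonated before it transfers the acyl group, leaving an O-arylated acid with no C4a–C4 bond.
- The carbanion may still lose the sulfonate at high temperature.

Partial cleavage of the tosylate by the liberated methoxide would be harmless, since it leads to 17. The fallback uses only classical chemistry, sets out from acid chloride 2 and returns at 18, giving up convergence with the aryne arm:
- Commercial 1-(2-hydroxy-3,4,6-trimethoxyphenyl)ethan-1-one F1 is O-aroylated with 2 in pyridine to 2-acetyl-3,5,6-trimethoxyphenyl 3,4,5-trimethoxybenzoate F2.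
- Baker–Venkataraman rearrangement (KOH, pyridine) gives 1-(2-hydroxy-3,4,6-trimethoxyphenyl)-3-(3,4,5-trimethoxyphenyl)propane-1,3-dione F3.
- Cyclodehydration (H2SO4, AcOH) gives 5,7,8-trimethoxy-2-(3,4,5-trimethoxyphenyl)-4H-chromen-4-one F4.
- Dimethyldioxirane epoxidises the C2–C3 double bond to rac-2,3-epoxy-5,7,8-trimethoxy-2-(3,4,5-trimethoxyphenyl)chroman-4-one F5, which a trace of TsOH opens to 3-hydroxy-5,7,8-trimethoxy-2-(3,4,5-trimethoxyphenyl)-4H-chromen-4-one F6.
- BCl3 in CH2Cl2 at low temperature removes the methyl group peri to the carbonyl under chelation control and gives 18.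

**Step 7.** Site selectivity may be poor: sulfonylation at the hindered oxygen or at both. The fallback differentiates the oxygens by mechanism instead of by hindrance; it sets out from 8 and returns at 13. Silylation and bromine–lithium exchange as in step 6 give lithium phenoxide 10, which is trapped at −78 °C with Tf2O on the oxygen that has just given up its silyl group. This gives 3,4-dimethoxy-2-(trimethylsilyl)-6-[(trimethylsilyl)oxy]phenyl trifluoromethanesulfonate F7. Dilute citric acid in aqueous methanol frees the other phenol, 6-hydroxy-3,4-dimethoxy-2-(trimethylsilyl)phenyl trifluoromethanesulfonate F8, and tosylation of this single hydroxyl (TsCl, Et3N) gives 13.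

**Step 2.** C-Methylation of the enolate may compete with O-methylation. The fallback forms the enol ether without an enolate alkylation; it sets out from 3 and returns at 4. Trimethyl orthoformate with catalytic TsOH in methanol converts the ketone into the ketal methyl 2-(benzyloxy)-3,3-dimethoxy-3-(3,4,5-trimethoxyphenyl)propanoate F9, which loses methanol on heating in toluene with the same acid to give 4.

**Step 3.** Hydroxide may attack C3 with loss of methoxide, and the enol ether may hydrolyse during acidification, leading on to decarboxylation. The fallback avoids water and the free acid; it sets out from 4 and returns at 16. KOSiMe3 in dry THF cleaves the methyl ester to potassium (2E)-2-(benzyloxy)-3-methoxy-3-(3,4,5-trimethoxyphenyl)prop-2-enoate F10. This salt is used directly with 13 and CsF in step 9, which also removes the acid proton that could quench the C4a carbanion.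

**Step 5.** The electron-rich catechol may be oxidised further under alkaline peroxide. The fallback keeps both oxygens acylated until the end; it sets out from 7 and returns at 8. Acetylation (Ac2O, pyridine) gives 2-bromo-6-formyl-3,4-dimethoxyphenyl acetate F11. Baeyer–Villiger oxidation with mCPBA in CH2Cl2 gives 2-bromo-6-(formyloxy)-3,4-dimethoxyphenyl acetate F12. Methanolysis of both esters with HCl in degassed methanol gives 8.

## Further compounds

F1 | step 9 | 1-(2-hydroxy-3,4,6-trimethoxyphenyl)ethan-1-one | CC(=O)c1c(OC)cc(OC)c(OC)c1O
F2 | step 9 | 2-acetyl-3,5,6-trimethoxyphenyl 3,4,5-trimethoxybenzoate | CC(=O)c1c(OC)cc(OC)c(OC)c1OC(=O)c1cc(OC)c(OC)c(OC)c1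
F3 | step 9 | 1-(2-hydroxy-3,4,6-trimethoxyphenyl)-3-(3,4,5-trimethoxyphenyl)propane-1,3-dione | COc1cc(OC)c(C(=O)CC(=O)c2cc(OC)c(OC)c(OC)c2)c(O)c1OC
F4 | step 9 | 5,7,8-trimethoxy-2-(3,4,5-trimethoxyphenyl)-4H-chromen-4-one | COc1cc(-c2cc(=O)c3c(OC)cc(OC)c(OC)c3o2)cc(OC)c1OC
F5 | step 9 | rac-2,3-epoxy-5,7,8-trimethoxy-2-(3,4,5-trimethoxyphenyl)chroman-4-one (cis-fused oxirane; one enantiomer drawn) | O=C1[C@H]2O[C@@]2(c3cc(OC)c(OC)c(OC)c3)Oc3c(OC)c(OC)cc(OC)c31
F6 | step 9 | 3-hydroxy-5,7,8-trimethoxy-2-(3,4,5-trimethoxyphenyl)-4H-chromen-4-one | COc1cc(-c2oc3c(OC)c(OC)cc(OC)c3c(=O)c2O)cc(OC)c1OC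
F7 | step 7 | 3,4-dimethoxy-2-(trimethylsilyl)-6-[(trimethylsilyl)oxy]phenyl trifluoromethanesulfonate | COc1cc(O[Si](C)(C)C)c(OS(=O)(=O)C(F)(F)F)c([Si](C)(C)C)c1OC
F8 | step 7 | 6-hydroxy-3,4-dimethoxy-2-(trimethylsilyl)phenyl trifluoromethanesulfonate | COc1cc(O)c(OS(=O)(=O)C(F)(F)F)c([Si](C)(C)C)c1OC
F9 | step 2 | methyl 2-(benzyloxy)-3,3-dimethoxy-3-(3,4,5-trimethoxyphenyl)propanoate (racemic; one enantiomer drawn) | COC(=O)[C@@H](OCc1ccccc1)C(OC)(OC)c1cc(OC)c(OC)c(OC)c1
F10 | step 3 | potassium (2E)-2-(benzyloxy)-3-methoxy-3-(3,4,5-trimethoxyphenyl)prop-2-enoate | [K+].[O-]C(=O)/C(OCc1ccccc1)=C(\OC)c1cc(OC)c(OC)c(OC)c1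
F11 | step 5 | 2-bromo-6-formyl-3,4-dimethoxyphenyl acetate | CC(=O)Oc1c(Br)c(OC)c(OC)cc1C=O
F12 | step 5 | 2-bromo-6-(formyloxy)-3,4-dimethoxyphenyl acetate | CC(=O)Oc1c(Br)c(OC)c(OC)cc1OC=O
A1 | alternative 1 | rac-2-(benzyloxy)-1-[3,4,6-trimethoxy-2-(methoxymethoxy)phenyl]-3-(3,4,5-trimethoxyphenyl)propane-1,3-dione (one enantiomer drawn) | COCOc1c(C(=O)[C@H](OCc2ccccc2)C(=O)c2cc(OC)c(OC)c(OC)c2)c(OC)cc(OC)c1OC
A2 | alternative 1 | 2-iodo-1,4,5-trimethoxy-3-(methoxymethoxy)benzene | COCOc1c(I)c(OC)cc(OC)c1OC
A3 | alternative 1 | 2-(benzyloxy)-1-(3,4,5-trimethoxyphenyl)ethan-1-one | O=C(COCc1ccccc1)c1cc(OC)c(OC)c(OC)c1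
A4 | alternative 1 | carbon monoxide | [C-]#[O+]
A5 | alternative 1 | 3-(benzyloxy)-5,7,8-trimethoxy-2-(3,4,5-trimethoxyphenyl)-4H-chromen-4-one | COc1cc(-c2oc3c(OC)c(OC)cc(OC)c3c(=O)c2OCc2ccccc2)cc(OC)c1OC
A6 | alternative 2 | rac-(2R,3R)-5-(benzyloxy)-3-hydroxy-7,8-dimethoxy-2-(3,4,5-trimethoxyphenyl)chroman-4-one (trans; one enantiomer drawn) | COc1cc(OCc2ccccc2)c2c(c1OC)O[C@H](c1cc(OC)c(OC)c(OC)c1)[C@@H](O)C2=O
A7 | alternative 2 | rac-2-[3-(benzyloxy)-2-formyl-5,6-dimethoxyphenoxy]-2-(3,4,5-trimethoxyphenyl)acetaldehyde (one enantiomer drawn) | O=C[C@@H](Oc1c(C=O)c(OCc2ccccc2)cc(OC)c1OC)c1cc(OC)c(OC)c(OC)c1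
A8 | alternative 3 | 3-(benzyloxy)-5,7-dihydroxy-8-methoxy-2-(3,4,5-trimethoxyphenyl)-4H-chromen-4-one | COc1cc(-c2oc3c(OC)c(O)cc(O)c3c(=O)c2OCc2ccccc2)cc(OC)c1OC
A9 | alternative 3 | rac-methyl 4-[5-(benzyloxy)-4-oxo-6-(3,4,5-trimethoxyphenyl)-4H-pyran-2-yl]-4-methoxy-3-oxobutanoate (one enantiomer drawn) | COC(=O)CC(=O)[C@H](OC)c1cc(=O)c(OCc2ccccc2)c(-c2cc(OC)c(OC)c(OC)c2)o1
A10 | alternative 3 | kojic acid (5-hydroxy-2-(hydroxymethyl)-4H-pyran-4-one) | O=c1cc(CO)occ1O
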